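**Plan**

1. Numbering: C1 acetoxy carbon, C2=C3(CH3) ring alkene, C4 ring ketone, C5=C6 exocyclic alkene, C7(CH3) and C10 oxolane carbons, C11 C(CH3)2, C14 CH(CH3), C15 macrocycle ketone.
2. Enabling feature: in the cyclopentenone ring C1–C2–C3–C4–C5 the ketone C4 sits next to the exocyclic C5=C6 alkene, so the C4–C5 bond plus that alkene equal a syn addition of a formyl C4–H across a C5≡C6 alkyne held in the 12-membered carbocycle C1/C5–C15.
3. Cuts, last-formed bond first: C4–C5 (hydroacylation), C13–C14 (macrocycle), C14–C15 (ethyl ketone), C1–C5 (alkynylation of a keto ester), C1–C2 (alkenyllithium on oxalate), C11–C12 (radical Giese addition), C10–O (epoxide opening).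
4. Forward: the oxolane is made first from (S)-linalool, the two fragments are joined at C1–C5, the 12-membered ring closes at C13–C14, and the cyclopentenone ring closes last.
5. Stereochemistry: C7 from (S)-linalool; C10 from Shi epoxidation and inverting 5-exo opening; C1 from ligand-controlled zinc acetylide addition; C14 from alkylation of a lithium-chelated Z-enolate; the Z-enal from anti-carbomagnesiation; the exocyclic alkene from syn addition.

Key step: step 17

Assumption: the amino alcohol in step 10 is used as the enantiomer that delivers the acetylide to the Si face of the ketone.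

**Route**

Step 1
Reactants: 1 (S)-linalool
Product: 3 2-[(2S,5S)-5-ethenyl-5-methyloxolan-2-yl]propan-2-ol (furanoid linalool oxide; vinyl trans to the hydroxyisopropyl group), via epoxide 2 (not isolated)
Conditions: Shi ketone from D-fructose (0.3 equiv), Oxone (2KHSO5·KHSO4·K2SO4), K2CO3, Bu4NHSO4, MeCN/CH2(OMe)2/aq. Na2B4O7 buffer, 0 °C; then CSA (cat.), CH2Cl2, 0 °C
Reagents that add atoms: potassium peroxymonosulfate (active part of Oxone), [K+].[O-]S(=O)(=O)OO
Why: Shi epoxidation touches only the electron-rich trisubstituted alkene and its spiro transition state should give the (6R)-epoxide; acid then lets the tertiary hydroxyl open it 5-exo at the secondary carbon with inversion, which sets C10 as S while C7 is carried over from linalool (any pyranoid isomer would be removed by chromatography).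

Step 2
Reactants: 3 2-[(2S,5S)-5-ethenyl-5-methyloxolan-2-yl]propan-2-ol
Product: 5 (2S,5S)-5-(2-hydroxypropan-2-yl)-2-methyloxolane-2-carbaldehyde, via ozonide 4 (not isolated)
Conditions: O3, CH2Cl2, −78 °C; then Me2S, −78 °C to rt
Reagents that add atoms: ozone, [O-][O+]=O
Why: Ozonolysis with reductive work-up cleaves the only alkene; the α-carbon C7 is quaternary and cannot epimerise, and the trans hydroxyisopropyl group cannot reach the formyl group to form a lactol.

Step 3
Reactants: 5 (2S,5S)-5-(2-hydroxypropan-2-yl)-2-methyloxolane-2-carbaldehyde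
Product: 6 2-[(2S,5S)-5-ethynyl-5-methyloxolan-2-yl]propan-2-ol
Conditions: dimethyl (1-diazo-2-oxopropyl)phosphonate, K2CO3, MeOH, 0 °C to rt
Reagents that add atoms: dimethyl (1-diazo-2-oxopropyl)phosphonate, CC(=O)C(=[N+]=[N-])P(=O)(OC)OC
Why: The Ohira–Bestmann form of the Seyferth–Gilbert homologation converts a non-enolisable aldehyde into the terminal alkyne (C6 from the aldehyde, C5 from the reagent) under mild carbonate conditions.

Step 4
Reactants: 6 2-[(2S,5S)-5-ethynyl-5-methyloxolan-2-yl]propan-2-ol
Product: 8 cesium 2-[(2S,5S)-5-ethynyl-5-methyloxolan-2-yl]propan-2-yl oxalate, via methyl oxalate 7 (not isolated)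
Conditions: ClC(O)CO2Me, Et3N, DMAP (cat.), CH2Cl2, 0 °C to rt; then CsOH (1.0 equiv), THF/H2O, rt
Reagents that add atoms: methyl chlorooxoacetate, COC(=O)C(=O)Cl; cesium hydroxide, [Cs+].[OH-]
Why: DMAP-catalysed acylation of the tertiary alcohol followed by saponification of the unhindered methyl ester with one equivalent of hydroxide gives the tert-alkyl oxalate salt used as a radical precursor.

Step 5
Reactants: 8 cesium 2-[(2S,5S)-5-ethynyl-5-methyloxolan-2-yl]propan-2-yl oxalate; 9 vinylboronic acid pinacol ester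
Product: 11 3-[(2S,5S)-5-ethynyl-5-methyloxolan-2-yl]-3-methylbutan-1-ol, via pinacol boronate 10 (not isolated)
Conditions: Ir[dF(CF3)ppy]2(dtbbpy)PF6 (1 mol %), H2O (10 equiv), DME/DMF 3:1, blue LEDs, 60 °C; then H2O2, aq. NaOH, 0 °C
Reagents that add atoms: hydrogen peroxide, OO
Why: Photoredox oxidation of the oxalate and loss of two CO2 give the tertiary C11 radical, which adds to the vinyl boronate (Giese reaction), the α-boryl radical is reduced and protonated, and the C–B bond is oxidised to the primary alcohol; C11 is not a stereocentre and the trans ethynyl group is out of reach of the radical.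

Step 6
Reactants: 11 3-[(2S,5S)-5-ethynyl-5-methyloxolan-2-yl]-3-methylbutan-1-ol
Product: 12 (2S,5S)-5-(4-bromo-2-methylbutan-2-yl)-2-ethynyl-2-methyloxolane
Conditions: CBr4, PPh3, CH2Cl2, 0 °C
Reagents that add atoms: tetrabromomethane, BrC(Br)(Br)Br
Why: The Appel reaction converts the unhindered primary alcohol into the bromide, which tolerates the amine and Grignard reagents of steps 10 and 11 better than an iodide would.

Step 7
Reactants: 13 prop-2-yn-1-ol
Product: 15 (Z)-3-iodo-2-methylprop-2-en-1-ol, via alkenylmagnesium alkoxide 14 (not isolated)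
Conditions: MeMgBr (2.5 equiv), CuI (0.1 equiv), THF, −10 °C to rt; then I2, −78 to 0 °C
Reagents that add atoms: methylmagnesium bromide, C[Mg]Br; iodine, [I][I]
Why: Copper-catalysed anti-carbomagnesiation of the propargylic alkoxide puts methyl on C3 and magnesium on C2 in a five-membered chelate, and iodinolysis with retention fixes the Z geometry in which C4 is cis to the future C1.

Step 8
Reactants: 15 (Z)-3-iodo-2-methylprop-2-en-1-ol
Product: 16 tert-butyl{[(2Z)-3-iodo-2-methylprop-2-en-1-yl]oxy}dimethylsilane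
Conditions: TBSCl, imidazole, CH2Cl2, rt
Reagents that add atoms: tert-butyldimethylsilyl chloride, CC(C)(C)[Si](C)(C)Cl
Why: Standard silylation of a primary alcohol gives an ether that survives organolithium, Grignard and enolate chemistry and is removed later under acidic fluoride conditions.

Step 9
Reactants: 16 tert-butyl{[(2Z)-3-iodo-2-methylprop-2-en-1-yl]oxy}dimethylsilane; 17 dimethyl oxalate
Product: 19 methyl (Z)-5-[(tert-butyldimethylsilyl)oxy]-4-methyl-2-oxopent-3-enoate, via vinyllithium 18 (not isolated)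
Conditions: t-BuLi (2.0 equiv), Et2O, −78 °C; then cannulated into 17 (3 equiv), THF, −78 °C
Reagents that add atoms: none
Why: Iodine–lithium exchange proceeds with retention of alkene geometry, and inverse addition to excess oxalate stops at mono-acylation because the tetrahedral adduct is stable at −78 °C.

Step 10
Reactants: 12 (2S,5S)-5-(4-bromo-2-methylbutan-2-yl)-2-ethynyl-2-methyloxolane; 19 methyl (Z)-5-[(tert-butyldimethylsilyl)oxy]-4-methyl-2-oxopent-3-enoate
Product: 20 methyl (2S,3Z)-2-{[(2S,5S)-5-(4-bromo-2-methylbutan-2-yl)-2-methyloxolan-2-yl]ethynyl}-5-[(tert-butyldimethylsilyl)oxy]-2-hydroxy-4-methylpent-3-enoate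
Conditions: Zn(OTf)2 (0.2 equiv), threo-3-[(tert-butyldimethylsilyl)oxy]-2-(dimethylamino)-1-(4-nitrophenyl)propan-1-ol (0.22 equiv, enantiomer as required for (S)-C1), Et3N (0.3 equiv), toluene, 70 °C
Reagents that add atoms: none
Why: Zinc triflate and amine generate the zinc acetylide in the chiral amino alkoxide pocket and it adds 1,2 to the activated ketone (catalytic asymmetric alkynylation of an α-keto ester); Si-face delivery gives (S)-C1 and forms C1–C5, and the primary bromide is inert to the small amount of hindered amine.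

Step 11
Reactants: 20 methyl (2S,3Z)-2-{[(2S,5S)-5-(4-bromo-2-methylbutan-2-yl)-2-methyloxolan-2-yl]ethynyl}-5-[(tert-butyldimethylsilyl)oxy]-2-hydroxy-4-methylpent-3-enoate
Product: 22 (4S,5Z)-4-{[(2S,5S)-5-(4-bromo-2-methylbutan-2-yl)-2-methyloxolan-2-yl]ethynyl}-7-[(tert-butyldimethylsilyl)oxy]-4-hydroxy-6-methylhept-5-en-3-one, via Weinreb amide 21 (not isolated)
Conditions: MeNH(OMe)·HCl, i-PrMgCl, THF, −20 to 0 °C; then EtMgBr, 0 °C
Reagents that add atoms: ethylmagnesium bromide, CC[Mg]Br
Why: The magnesium amide converts the α-hydroxy ester into the Weinreb amide, whose chelated tetrahedral adduct with EtMgBr stops at the ethyl ketone (Weinreb ketone synthesis); this installs C14 with its methyl and leaves quaternary C1 untouched.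

Step 12
Reactants: 22 (4S,5Z)-4-{[(2S,5S)-5-(4-bromo-2-methylbutan-2-yl)-2-methyloxolan-2-yl]ethynyl}-7-[(tert-butyldimethylsilyl)oxy]-4-hydroxy-6-methylhept-5-en-3-one
Product: 23 (4S,5Z)-7-[(tert-butyldimethylsilyl)oxy]-4-hydroxy-4-{[(2S,5S)-5-(4-iodo-2-methylbutan-2-yl)-2-methyloxolan-2-yl]ethynyl}-6-methylhept-5-en-3-one
Conditions: NaI, NaHCO3, acetone, 50 °C
Reagents that add atoms: sodium iodide, [Na+].[I-]
Why: The Finkelstein exchange is driven by precipitation of NaBr and supplies the more reactive primary iodide needed for a slow ring closure with a lithium enolate.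

Step 13
Reactants: 23 (4S,5Z)-7-[(tert-butyldimethylsilyl)oxy]-4-hydroxy-4-{[(2S,5S)-5-(4-iodo-2-methylbutan-2-yl)-2-methyloxolan-2-yl]ethynyl}-6-methylhept-5-en-3-one
Product: 25 (1S,7S,10S,14R)-macrocyclic hydroxy ketone (ring closed at C13–C14; C1–OH; C4–OTBS; C15 ketone), via dilithium enolate alkoxide 24 (not isolated)
Conditions: LiN(SiMe3)2 (2.2 equiv), THF (0.002 M, slow addition of 23), −78 °C; then 0 °C
Reagents that add atoms: none
Why: Intramolecular C-alkylation of a ketone enolate at high dilution: the base gives the lithium alkoxide and the Z-enolate (methyl syn to oxygen, away from quaternary C1), the lithium bridge holds the C1–O bond in the enolate plane so that the alkynyl arm lies under one face and the alkenyl arm over the other, and the iodide tethered through the alkyne can reach C14 only on the alkyne face, which corresponds to (14R).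

Step 14
Reactants: 25 (1S,7S,10S,14R)-macrocyclic hydroxy ketone
Product: 26 (1S,7S,10S,14R)-macrocyclic acetoxy ketone (C1–OAc; C4–OTBS)
Conditions: Ac2O, DMAP, Et3N, CH2Cl2, rt
Reagents that add atoms: acetic anhydride, CC(=O)OC(C)=O
Why: DMAP-catalysed acylation reaches the tertiary propargylic alcohol because the alkyne keeps it open, and the weak amine base does not enolise the hindered C15 ketone, so C14 is kept.

Step 15
Reactants: 26 (1S,7S,10S,14R)-macrocyclic acetoxy ketone
Product: 27 (1S,7S,10S,14R)-macrocyclic acetoxy ketone with free (Z)-allylic alcohol at C4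
Conditions: HF·pyridine, pyridine/THF, 0 °C
Reagents that add atoms: none
Why: Acidic fluoride cleaves the primary silyl ether without generating an alkoxide, which suppresses acetyl transfer from the C1 oxygen to the cis C4 oxygen.

Step 16
Reactants: 27 (1S,7S,10S,14R)-macrocyclic acetoxy ketone with free (Z)-allylic alcohol at C4
Product: 28 (1S,7S,10S,14R)-macrocyclic propargylic acetate bearing the (Z)-CH=C(CH3)CHO arm on C1
Conditions: Dess–Martin periodinane, NaHCO3, CH2Cl2, 0 °C
Reagents that add atoms: none
Why: Buffered Dess–Martin oxidation converts the allylic alcohol into the enal under neutral conditions that keep the Z geometry, the acetate and the C14 centre; with C1 acetylated the enal cannot close to a lactol.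

Step 17
Reactants: 28 (1S,7S,10S,14R)-macrocyclic propargylic acetate bearing the (Z)-CH=C(CH3)CHO arm on C1
Product: 29 CNP0144863.1
Conditions: [Rh(nbd)(dppe)]BF4 (10 mol %; nbd = norbornadiene, dppe = 1,2-bis(diphenylphosphino)ethane) treated with H2 then argon to give [Rh(dppe)]BF4, acetone, 25 °C
Reagents that add atoms: none
Why: Oxidative addition of the formyl C4–H bond to cationic monovalent rhodium gives an acyl rhodium hydride, the C5≡C6 alkyne inserts syn into Rh–H to give a six-membered acyl alkenyl rhodacycle, and C4–C5 reductive elimination releases the catalyst. The closest known reaction is the rhodium-catalysed intramolecular hydroacylation of 5-alkynals to α-alkylidenecyclopentanones. The cyclopentenone ring C1–C2–C3–C4–C5 closes in the 5-exo-dig mode with C6 exocyclic. No stereocentre is formed; the alkene geometry (H on C6 cis to C4, C7 cis to C1) follows from syn addition and is the only one the 12-membered ring can hold. The step needs exo over endo closure and hydroacylation over decarbonylation: the six-membered rhodacycle is favoured over the seven-membered one, the Z-enal and the quaternary C1 hold the formyl group beside the alkyne, and the chelating diphosphine disfavours CO loss.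

**Compound list**

1 | (S)-linalool | C=C[C@@](C)(O)CCC=C(C)C | starting material
2 | (3S,6R)-6,7-epoxylinalool (not isolated) | C=C[C@@](C)(O)CC[C@H]1OC1(C)C | intermediate
3 | 2-[(2S,5S)-5-ethenyl-5-methyloxolan-2-yl]propan-2-ol | C=C[C@]1(C)CC[C@H](O1)C(C)(C)O | intermediate
4 | 1,2,4-trioxolane (ozonide) of 3 (not isolated) | C1(OOCO1)[C@]2(C)CC[C@H](O2)C(C)(C)O | intermediate
5 | (2S,5S)-5-(2-hydroxypropan-2-yl)-2-methyloxolane-2-carbaldehyde | O=C[C@]1(C)CC[C@H](O1)C(C)(C)O | intermediate
6 | 2-[(2S,5S)-5-ethynyl-5-methyloxolan-2-yl]propan-2-ol | C#C[C@]1(C)CC[C@H](O1)C(C)(C)O | intermediate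
7 | methyl 2-[(2S,5S)-5-ethynyl-5-methyloxolan-2-yl]propan-2-yl oxalate (not isolated) | C#C[C@]1(C)CC[C@H](O1)C(C)(C)OC(=O)C(=O)OC | intermediate
8 | cesium 2-[(2S,5S)-5-ethynyl-5-methyloxolan-2-yl]propan-2-yl oxalate | C#C[C@]1(C)CC[C@H](O1)C(C)(C)OC(=O)C(=O)[O-].[Cs+] | intermediate
9 | vinylboronic acid pinacol ester | C=CB1OC(C)(C)C(C)(C)O1 | starting material
10 | pinacol boronate of 11 (C13–Bpin; not isolated) | C#C[C@]1(C)CC[C@H](O1)C(C)(C)CCB1OC(C)(C)C(C)(C)O1 | intermediate
11 | 3-[(2S,5S)-5-ethynyl-5-methyloxolan-2-yl]-3-methylbutan-1-ol | C#C[C@]1(C)CC[C@H](O1)C(C)(C)CCO | intermediate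
12 | (2S,5S)-5-(4-bromo-2-methylbutan-2-yl)-2-ethynyl-2-methyloxolane | C#C[C@]1(C)CC[C@H](O1)C(C)(C)CCBr | intermediate
13 | prop-2-yn-1-ol | C#CCO | starting material
14 | (Z)-alkenylmagnesium bromide alkoxide from carbomagnesiation (not isolated) | Br[Mg]/C=C(C)\CO[Mg]Br | intermediate
15 | (Z)-3-iodo-2-methylprop-2-en-1-ol | I/C=C(C)\CO | intermediate
16 | tert-butyl{[(2Z)-3-iodo-2-methylprop-2-en-1-yl]oxy}dimethylsilane | I/C=C(C)\CO[Si](C)(C)C(C)(C)C | intermediate
17 | dimethyl oxalate | COC(=O)C(=O)OC | starting material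
18 | (Z)-vinyllithium from 16 (not isolated) | [Li]/C=C(C)\CO[Si](C)(C)C(C)(C)C | intermediate
19 | methyl (Z)-5-[(tert-butyldimethylsilyl)oxy]-4-methyl-2-oxopent-3-enoate | COC(=O)C(=O)/C=C(C)\CO[Si](C)(C)C(C)(C)C | intermediate
20 | methyl (2S,3Z)-2-{[(2S,5S)-5-(4-bromo-2-methylbutan-2-yl)-2-methyloxolan-2-yl]ethynyl}-5-[(tert-butyldimethylsilyl)oxy]-2-hydroxy-4-methylpent-3-enoate | COC(=O)[C@](O)(/C=C(C)\CO[Si](C)(C)C(C)(C)C)C#C[C@]1(C)CC[C@H](O1)C(C)(C)CCBr | intermediate
21 | N-methoxy-N-methyl amide of 20 (not isolated) | CON(C)C(=O)[C@](O)(/C=C(C)\CO[Si](C)(C)C(C)(C)C)C#C[C@]1(C)CC[C@H](O1)C(C)(C)CCBr | intermediate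
22 | (4S,5Z)-4-{[(2S,5S)-5-(4-bromo-2-methylbutan-2-yl)-2-methyloxolan-2-yl]ethynyl}-7-[(tert-butyldimethylsilyl)oxy]-4-hydroxy-6-methylhept-5-en-3-one | CCC(=O)[C@](O)(/C=C(C)\CO[Si](C)(C)C(C)(C)C)C#C[C@]1(C)CC[C@H](O1)C(C)(C)CCBr | intermediate
23 | (4S,5Z)-7-[(tert-butyldimethylsilyl)oxy]-4-hydroxy-4-{[(2S,5S)-5-(4-iodo-2-methylbutan-2-yl)-2-methyloxolan-2-yl]ethynyl}-6-methylhept-5-en-3-one | CCC(=O)[C@](O)(/C=C(C)\CO[Si](C)(C)C(C)(C)C)C#C[C@]1(C)CC[C@H](O1)C(C)(C)CCI | intermediate
24 | dilithium Z-enolate alkoxide of 23 (not isolated) | C/C=C(\O[Li])[C@](O[Li])(/C=C(C)\CO[Si](C)(C)C(C)(C)C)C#C[C@]1(C)CC[C@H](O1)C(C)(C)CCI | intermediate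
25 | (1S,7S,10S,14R)-macrocyclic hydroxy ketone: 12-membered carbocycle C1–C5≡C6–C7–C8–C9–C10–C11–C12–C13–C14–C15 with C7–O–C10 oxolane bridge; C1 carries OH and the (Z)-CH=C(CH3)CH2OTBS arm; C15 ketone | O[C@@]1(/C=C(C)\CO[Si](C)(C)C(C)(C)C)C#C[C@]2(C)CC[C@H](O2)C(C)(C)CC[C@@H](C)C1=O | intermediate
26 | acetate of 25 at the C1 oxygen | CC(=O)O[C@@]1(/C=C(C)\CO[Si](C)(C)C(C)(C)C)C#C[C@]2(C)CC[C@H](O2)C(C)(C)CC[C@@H](C)C1=O | intermediate
27 | desilylated 26 with free (Z)-allylic alcohol at C4 | CC(=O)O[C@@]1(/C=C(C)\CO)C#C[C@]2(C)CC[C@H](O2)C(C)(C)CC[C@@H](C)C1=O | intermediate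
28 | macrocyclic propargylic acetate with the (Z)-enal on C1 (hydroacylation precursor) | CC(=O)O[C@@]1(/C=C(C)\C=O)C#C[C@]2(C)CC[C@H](O2)C(C)(C)CC[C@@H](C)C1=O | intermediate
29 | CNP0144863.1 | CC(=O)O[C@@]12C=C(C)C(=O)/C1=C/[C@]1(C)CC[C@H](O1)C(C)(C)CC[C@@H](C)C2=O | target

**Count**

Total: 17 steps. Longest linear sequence: 14 steps (steps 1–6, then 10–17); steps 7–9 make the second fragment.

**Steps most likely to fail**

Step 13. Oligomerisation or O-alkylation may outrun closure of the strained cycloalkyne ring, or the lithium chelate may loosen so that the enolate is attacked on its other face. The fallback sets out from Weinreb amide 21, isolated for this purpose. Lithiated ethyl phenyl sulfone is added to give the β-keto sulfone F1. Its doubly stabilised carbanion is closed on the bromide with Cs2CO3 and catalytic NaI in MeCN at high dilution to give the macrocyclic α-sulfonyl ketone F2. SmI2 in THF/MeOH at −78 °C, where the α-hydroxy ketone is not reduced, removes the sulfone and returns to 25. Chelate control is given up in this variant, so the C14 epimers would be equilibrated with DBU and separated.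

Step 10. Facial selectivity at the keto ester may be poor, or the Z-enone may isomerise under zinc triflate and amine at 70 °C. The fallback sets out from 12 and 19. The alkyne is deprotonated with n-BuLi at −78 °C, transmetallated with CeCl3 and added to 19 at −78 °C, where isomerisation is not expected. Without a ligand this gives 20 together with its C1 epimer F3. The two are diastereomers and are separated by chromatography, and 20 re-enters the route.

Step 17. The acyl rhodium hydride may lose CO, the Z-enal may isomerise, or rhodium may trigger a 1,3-acyloxy shift of the propargylic acetate before C–H activation. The fallback sets out from 28. Pinnick oxidation (NaClO2, NaH2PO4, 2-methylbut-2-ene) gives the Z-enoic acid F4. PhSeSePh and PBu3 convert it into the phenyl selenoester F5. Bu3SnH and AIBN in benzene at 80 °C generate the acyl radical, which closes 5-exo-dig onto C5; the vinyl radical at C6 takes hydrogen and the ring allows only the required alkene geometry, giving 29.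

**Further compounds**

F1 | step 13 | β-keto sulfone: C15 ketone of the open chain flanked by C14H(CH3)SO2Ph; C1–OH; C13–Br | CC(C(=O)[C@](O)(/C=C(C)\CO[Si](C)(C)C(C)(C)C)C#C[C@]1(C)CC[C@H](O1)C(C)(C)CCBr)S(=O)(=O)c1ccccc1
F2 | step 13 | macrocyclic α-phenylsulfonyl ketone (C14 quaternary; configuration open) | O[C@@]1(/C=C(C)\CO[Si](C)(C)C(C)(C)C)C#C[C@]2(C)CC[C@H](O2)C(C)(C)CCC(C)(S(=O)(=O)c2ccccc2)C1=O
F3 | step 10 | (2R)-epimer of 20 at C1 | COC(=O)[C@@](O)(/C=C(C)\CO[Si](C)(C)C(C)(C)C)C#C[C@]1(C)CC[C@H](O1)C(C)(C)CCBr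
F4 | step 17 | (Z)-enoic acid from 28 (C4 carboxylic acid) | CC(=O)O[C@@]1(/C=C(C)\C(=O)O)C#C[C@]2(C)CC[C@H](O2)C(C)(C)CC[C@@H](C)C1=O
F5 | step 17 | Se-phenyl selenoester of F4 | CC(=O)O[C@@]1(/C=C(C)\C(=O)[Se]c2ccccc2)C#C[C@]3(C)CC[C@H](O3)C(C)(C)CC[C@@H](C)C1=O
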